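## Structural features

Cathayanon H is a 2,3-trans dihydroflavonol in which a benzo-fused dihydropyranone (rings A and C) carries phenyl ring B at C2. Ring A is a phloroglucinol-type 5,7-diol whose C5 hydroxyl sits peri to the C4 ketone, and ring B is a 4'-phenol flanked at C3' and C5' by two prenyl (3-methylbut-2-en-1-yl) groups. The only stereocentres are the neighbours C2 (benzylic, bonded to O1, R) and C3 (carbinol alpha to the ketone, R), with aryl and hydroxyl trans. The two trisubstituted alkenes are fragile: they are open to epoxidation, hydrogenation and acid-promoted cyclisation onto the adjacent 4'-OH to give a chroman. The beta-aryloxy ketone opens by E1cB to a chalcone under base and so erases C2, and the alpha-ketol can epimerise or be oxidised to the flavonol. The real difficulty is therefore not the small skeleton but setting C2 absolutely and C3 relative to it without opening ring C or touching the prenyl groups, with phenol protection that leaves without acid or hydrogen. The key step exploits the fact that, in an open precursor, C2 is an O1-bearing benzylic CH2 with a hydridic C–H while C3 is the alpha-carbon of the C4 aryl ketone, so that the C2–C3 bond of ring C can be made by inserting a C3 ketocarbenoid into that C–H bond.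

## Logic of the disconnections

**17 to 16.** The three phenolic O–H bonds are traced back to O–Si bonds. Fluoride buffered with acetic acid removes them, which avoids the strong acid that would threaten the ortho-prenylphenol and the free base that would threaten the ketol. The demand is that one mild reagent cleaves three aryl silyl ethers without touching C2 or C3.

**16 to 14.** The C3–O bond is cut. This removes one stereocentre and leaves a flavanone whose C2 aryl group can direct the oxidant. The forward step must form the enolate (15) without opening ring C and must use an oxidant that ignores trisubstituted alkenes.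

**14 to 13.** The C2–C3 bond is cut, which opens ring C and removes the last stereocentre. The precursor is achiral and its C2 is a benzylic ether methylene. The forward step needs a chiral catalyst that selects one of the two enantiotopic benzylic hydrogens and a carbenoid that prefers this C–H to every other site.

**13 to 10.** The diazo group is traced back to the methyl group of the aryl methyl ketone, by way of 11 and 12. This avoids diazomethane and an acid chloride on a hindered, electron-rich ring. The forward step must activate a di-ortho-substituted acetophenone under conditions the silyl ethers survive.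

**10 to 9 and 7.** The O1–C2 ether bond is cut, giving two fragments of similar size. The forward step is an etherification of the one free, chelated phenol of 9 with the primary benzylic hydroxyl of 7 under neutral conditions.

**9 to 8.** Two O–Si bonds are cut. The forward step relies on the intrinsic difference between the chelated hydroxyl and the other two.

**7 to 5, 4, and then 1 and 2.** The aryl–CH2OH bond is cut back to the aryl–Br bond of 5 (through 6), the O–Si bond back to 4, and the two aryl–prenyl bonds back to 1 and two equivalents of 2 (through 3). The bromine blocks the para position during ortho C-alkylation and later becomes the handle for the one-carbon unit. The forward demand is ortho C- over O-alkylation of a phenoxide, twice.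

## Other disconnections considered

Alternative 1: The cut removes C4a–C8a, C7–C8 and C6–C7, so ring A is grown and not bought.
- Precursor: the cyclobutenone A2, whose 2-acyl chain carries C4, C3 (as its methoxymethyl ether), C2 with ring B, and O1 as an ethynyl ether.
- Forward step: heating should trigger four-electron ring opening of A2, and the ketene unit so exposed adds across the tethered ynol ether. The new four-membered ring opens, closes by a six-electron electrocyclisation and tautomerises to A1, forming rings C and A together.
- In favour: three bonds and two rings arise in one operation, against one bond and one ring in step 7. On bond count it is the better plan.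
- In favour: both stereocentres would be set on an open chain, so no ring-C enolate is needed. On C3 this is better than the chosen plan, which depends on step 8.
- In favour: it uses no diazo compound, so it is at least the equal on hazard.
- Against: A2 is a benzylic alkynyl ether, a class prone to [3,3] rearrangement and to retro-ene loss of ketene at the temperatures that open cyclobutenones.
- Against: after ring opening, the ketene carbon can be captured by the acyl oxygen instead of the alkyne.
- Against: C3 lies next to a 1,3-dicarbonyl-like unit with a leaving group at C2, so epimerisation and elimination are likely.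
- Comparison: the mechanism is a thermal cascade with several branch points, against a single catalytic event in step 7. Preparing A2 would need clearly more steps than the six that lead to 13, so step economy is worse.

Alternative 2: The cut removes O1–C8a and C4–C4a.
- Partners: the silylaryl triflate A4 and the hydroxy ester A5.
- Forward step: CsF should release the aryne A6 from A4. The alkoxide of A5 should add at the aryne carbon remote from the flanking ether, and the aryl anion next to that ether should attack the ester to give A3.
- In favour: the plan is convergent.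
- In favour: the regiochemistry follows the inductive bias of a 3-alkoxyaryne, which makes it the equal of the chosen plan, where ring A is used intact.
- In favour: C3 arrives oxygenated with both stereocentres set by acyclic stereocontrol, which is better than steps 7 and 8 on stereochemical certainty if the centres survive.
- Against: A6 is indiscriminate, and the allylic hydrogens of the prenyl groups invite ene reactions.
- Against: a hindered secondary alkoxide is a mediocre aryne nucleophile.
- Against: after O-arylation the aryl anion can be quenched by proton transfer instead of acylation, which would leave only a diaryl ether.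
- Against: the alkoxide of A5 can undergo retro-aldol cleavage, and the basic fluoride medium threatens the alpha-centre.
- Against: A3 needs four acetal groups removed with acid next to an ortho-prenylphenol.
- Comparison: A4 and A5 each need several steps, so the route is not shorter than the chosen one. The chosen key step runs under neutral conditions, which is its main advantage here.

Alternative 3: The cut removes C3–C4.
- Precursor: the dialdehyde A8.
- Forward step: a chiral triazolium salt and a mild base should give a carbene that turns the aryl aldehyde into a Breslow intermediate. This adds to the aliphatic aldehyde, closing ring C and giving A7.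
- In favour: ketone and C3 hydroxyl arise together in a redox-neutral step. This is better than the chosen plan on redox economy and saves the separate hydroxylation of step 8.
- In favour: no metal and no diazo compound are involved.
- In favour: the trans ketol is the thermodynamic isomer, a point on which it equals the chosen plan.
- Against: the aryl aldehyde is 2,4,6-trioxygenated, so it is hindered and deactivated. The carbene should prefer the aliphatic aldehyde, and that polarity would place the ketone at C3 and the hydroxyl at C4, the wrong regiochemistry.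
- Against: the stereocentre of A8 is an alpha-aryl-alpha-aryloxy aldehyde carbon and should racemise under the base. The step would then have to set C2 and C3 together by dynamic kinetic resolution.
- Against: A7 keeps an acidic C3–H under the same conditions.
- Comparison: step count would be about equal to the chosen plan. Stereochemical integrity is weaker than in step 7, where C2 is set under neutral conditions.

Key step: step 7

**Remarks on the chemistry**
- Abbreviations: prenyl = 3-methylbut-2-en-1-yl; TBS = tert-butyldimethylsilyl; TIPS = triisopropylsilyl; DIAD = diisopropyl azodicarboxylate.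
- C2 is S in 14 and R in 16 and 17 with the same spatial arrangement, because the new C3 oxygen raises the CIP rank of C3 above ring B.
- The phenols of the key-step precursor are carried as silyl ethers, not acetal ethers. An acetal ether ortho to the diazoketone would offer a second O–CH2 group at the same 1,6-distance, and an oxygen able to form an ylide and shift its alkoxymethyl group. The ortho oxygen therefore carries TIPS, which has no O–CH hydrogen. With all three phenols as silyl ethers the end game needs no acid.
- The catalyst enantiomer that gives (2S)-14 is chosen by trial.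

## Route

Step 1
Reactants: 1 4-bromophenol; 2 prenyl bromide (1-bromo-3-methylbut-2-ene)
Product: 4 4-bromo-2,6-bis(3-methylbut-2-en-1-yl)phenol, via 4-bromo-2-prenylphenol 3 (not isolated)
Conditions: NaH (2.2 equiv), toluene, 0 °C to rt; then 2 (2.2 equiv), rt
Reagents that add atoms: prenyl bromide (second equivalent of 2), CC(C)=CCBr
Why: In a non-polar solvent the sodium phenoxide is a tight aggregate with its oxygen blocked by the cation, so the allylic bromide is attacked by the ortho carbon at its primary terminus (phenoxide ortho C-alkylation, linear prenyl group) and the dienone tautomerises to 3; the excess NaH re-forms the phenoxide of 3 and, with bromine blocking the para position, the second equivalent of 2 goes to the other ortho carbon.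

Step 2
Reactants: 4 4-bromo-2,6-bis(3-methylbut-2-en-1-yl)phenol
Product: 5 tert-butyl[4-bromo-2,6-bis(3-methylbut-2-en-1-yl)phenoxy]dimethylsilane
Conditions: TBSCl, imidazole, DMF, rt
Reagents that add atoms: tert-butyldimethylsilyl chloride, CC(C)(C)[Si](C)(C)Cl
Why: Standard silylation of a phenol; the two ortho prenyl groups slow it but make the resulting aryl silyl ether resistant to the basic steps that follow.

Step 3
Reactants: 5 tert-butyl[4-bromo-2,6-bis(3-methylbut-2-en-1-yl)phenoxy]dimethylsilane
Product: 7 [4-(tert-butyldimethylsilyloxy)-3,5-bis(3-methylbut-2-en-1-yl)phenyl]methanol, via aryllithium 6 (not isolated)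
Conditions: n-BuLi (1.05 equiv), THF, –78 °C; dry (CH2O)n (excess), –78 °C to rt; aq. NH4Cl
Reagents that add atoms: paraformaldehyde (as formaldehyde), C=O
Why: Bromine–lithium exchange is faster than any deprotonation at –78 °C, and the aryllithium 6 adds to formaldehyde released from paraformaldehyde (hydroxymethylation of an aryllithium); the silyl ether is para to the carbanion and cannot migrate to it.

Step 4
Reactants: 8 2,4,6-trihydroxyacetophenone (dried)
Product: 9 1-[2-hydroxy-4,6-bis(triisopropylsilyloxy)phenyl]ethanone
Conditions: TIPSCl (2.1 equiv), imidazole (4 equiv), DMF, 0 °C to rt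
Reagents that add atoms: triisopropylsilyl chloride, CC(C)[Si](Cl)(C(C)C)C(C)C
Why: Selective phenol silylation: the para hydroxyl and the ortho hydroxyl not hydrogen-bonded to the acetyl oxygen react, while the chelated hydroxyl is too hindered and deactivated for the bulky chloride and stays free for step 5.

Step 5
Reactants: 9 1-[2-hydroxy-4,6-bis(triisopropylsilyloxy)phenyl]ethanone; 7 [4-(tert-butyldimethylsilyloxy)-3,5-bis(3-methylbut-2-en-1-yl)phenyl]methanol
Product: 10 1-{2-[4-(tert-butyldimethylsilyloxy)-3,5-bis(3-methylbut-2-en-1-yl)benzyloxy]-4,6-bis(triisopropylsilyloxy)phenyl}ethanone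
Conditions: PPh3, DIAD, THF, 0 °C to rt
Reagents that add atoms: none
Why: Mitsunobu etherification: the acidic chelated phenol of 9 protonates the betaine and its phenoxide displaces the activated primary benzylic oxygen of 7 under neutral conditions that leave the silyl ethers and alkenes alone.

Step 6
Reactants: 10 1-{2-[4-(tert-butyldimethylsilyloxy)-3,5-bis(3-methylbut-2-en-1-yl)benzyloxy]-4,6-bis(triisopropylsilyloxy)phenyl}ethanone
Product: 13 2-diazo-1-{2-[4-(tert-butyldimethylsilyloxy)-3,5-bis(3-methylbut-2-en-1-yl)benzyloxy]-4,6-bis(triisopropylsilyloxy)phenyl}ethanone, via lithium enolate 11 (not isolated), via trifluoroacetyl ketone 12 (not isolated)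
Conditions: LiN(SiMe3)2 (1.1 equiv), THF, –78 °C; CF3CO2CH2CF3 (1.2 equiv), –78 °C; cold dilute HCl wash; then 4-acetamidobenzenesulfonyl azide (1.5 equiv), Et3N (1.5 equiv), H2O (1 equiv), MeCN, rt
Reagents that add atoms: 4-acetamidobenzenesulfonyl azide, CC(=O)Nc1ccc(cc1)S(=O)(=O)N=[N+]=[N-]
Why: Claisen-type trifluoroacetylation of the methyl ketone enolate gives the 1,3-diketone 12, which accepts the diazo group from the sulfonyl azide and loses the trifluoroacetyl group to the sulfonamide nitrogen (detrifluoroacetylative, Regitz-type diazo transfer). The medium is only mildly basic, so the aryl silyl ethers should survive.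

Step 7
Reactants: 13 2-diazo-1-{2-[4-(tert-butyldimethylsilyloxy)-3,5-bis(3-methylbut-2-en-1-yl)benzyloxy]-4,6-bis(triisopropylsilyloxy)phenyl}ethanone
Product: 14 (2S)-2-[4-(tert-butyldimethylsilyloxy)-3,5-bis(3-methylbut-2-en-1-yl)phenyl]-5,7-bis(triisopropylsilyloxy)chroman-4-one
Conditions: Rh2(PTTL)4, dirhodium tetrakis[N-phthaloyl-tert-leucinate] (divalent rhodium, 2 mol %) as a single enantiomer selected for (2S)-14, CH2Cl2, 0 °C, slow addition of 13 to high dilution
Reagents that add atoms: none
Why: Loss of N2 from 13 at an axial site of the dirhodium core gives an electrophilic ketocarbenoid at C3, which engages the benzylic C–H bond at C2 in a concerted, asynchronous three-centre transition state with hydride-transfer character, so that C2–C3 forms with retention at carbon and the catalyst is released. The closest known reaction type is the chiral dirhodium carboxylate-catalysed intramolecular C–H insertion of ortho-alkoxyaryl diazoketones into the O–CH bond, which gives chroman-4-ones. Ring C closes as a six-membered ring by 1,6-insertion, because the 1,5-position that carbenoids usually prefer is O1 and carries no hydrogen. C2 is the only new stereocentre and is set by the catalyst, whose phthalimido walls should differentiate the two enantiotopic benzylic hydrogens. The step needs selectivity for this C–H over ylide formation at O1 with a Stevens-type [1,2]-benzyl shift to a benzofuranone, over reaction at the other ortho oxygen, and over cyclopropanation of the prenyl alkenes. The para-silyloxy group of ring B makes the benzylic C–H hydridic, O1 is a weakly basic aryl ether oxygen, the C5 oxygen carries a bulky silyl group with no O–CH hydrogen and no migrating alkyl group, and slow addition at high dilution suppresses intermolecular cyclopropanation and carbene dimerisation.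

Step 8
Reactants: 14 (2S)-2-[4-(tert-butyldimethylsilyloxy)-3,5-bis(3-methylbut-2-en-1-yl)phenyl]-5,7-bis(triisopropylsilyloxy)chroman-4-one
Product: 16 (2R,3R)-2-[4-(tert-butyldimethylsilyloxy)-3,5-bis(3-methylbut-2-en-1-yl)phenyl]-3-hydroxy-5,7-bis(triisopropylsilyloxy)chroman-4-one, via lithium enolate 15 (not isolated)
Conditions: LiN(SiMe3)2 (1.1 equiv), THF, –78 °C; (±)-trans-3-phenyl-2-(phenylsulfonyl)oxaziridine (1.3 equiv), –78 °C; sat. NH4Cl at –78 °C
Reagents that add atoms: (±)-trans-3-phenyl-2-(phenylsulfonyl)oxaziridine, O=S(=O)(c1ccccc1)N1OC1c1ccccc1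
Why: Deprotonation at C3 gives the lithium enolate 15, and the N-sulfonyloxaziridine transfers oxygen to C3 (Davis enolate hydroxylation) without reacting with the prenyl alkenes at this temperature. The oxidant approaches anti to the pseudo-equatorial C2 aryl group, giving the 2,3-trans ketol, which is also the more stable diastereomer; the cold quench limits E1cB opening of ring C.

Step 9
Reactants: 16 (2R,3R)-2-[4-(tert-butyldimethylsilyloxy)-3,5-bis(3-methylbut-2-en-1-yl)phenyl]-3-hydroxy-5,7-bis(triisopropylsilyloxy)chroman-4-one
Product: 17 Cathayanon H, (2R,3R)-3,5,7-trihydroxy-2-[4-hydroxy-3,5-bis(3-methylbut-2-en-1-yl)phenyl]chroman-4-one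
Conditions: Bu4NF (3.3 equiv), AcOH (3.5 equiv), THF, 0 °C to rt
Reagents that add atoms: none
Why: Fluoride cleaves the three aryl silyl ethers (desilylation) while acetic acid protonates the phenoxides as they form, so the base-sensitive ketol and the acid-sensitive ortho-prenylphenol are both spared and neither stereocentre is touched.

## Compound list

1 | 4-bromophenol | Oc1ccc(Br)cc1 | starting material
2 | prenyl bromide (1-bromo-3-methylbut-2-ene) | CC(C)=CCBr | starting material
3 | 4-bromo-2-(3-methylbut-2-en-1-yl)phenol | CC(C)=CCc1cc(Br)ccc1O | intermediate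
4 | 4-bromo-2,6-bis(3-methylbut-2-en-1-yl)phenol | CC(C)=CCc1cc(Br)cc(CC=C(C)C)c1O | intermediate
5 | tert-butyl[4-bromo-2,6-bis(3-methylbut-2-en-1-yl)phenoxy]dimethylsilane | CC(C)=CCc1cc(Br)cc(CC=C(C)C)c1O[Si](C)(C)C(C)(C)C | intermediate
6 | [4-(tert-butyldimethylsilyloxy)-3,5-bis(3-methylbut-2-en-1-yl)phenyl]lithium | [Li]c1cc(CC=C(C)C)c(O[Si](C)(C)C(C)(C)C)c(CC=C(C)C)c1 | intermediate
7 | [4-(tert-butyldimethylsilyloxy)-3,5-bis(3-methylbut-2-en-1-yl)phenyl]methanol | CC(C)=CCc1cc(CO)cc(CC=C(C)C)c1O[Si](C)(C)C(C)(C)C | intermediate
8 | 2,4,6-trihydroxyacetophenone | CC(=O)c1c(O)cc(O)cc1O | starting material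
9 | 1-[2-hydroxy-4,6-bis(triisopropylsilyloxy)phenyl]ethanone | CC(=O)c1c(O)cc(O[Si](C(C)C)(C(C)C)C(C)C)cc1O[Si](C(C)C)(C(C)C)C(C)C | intermediate
10 | 1-{2-[4-(tert-butyldimethylsilyloxy)-3,5-bis(3-methylbut-2-en-1-yl)benzyloxy]-4,6-bis(triisopropylsilyloxy)phenyl}ethanone | CC(=O)c1c(O[Si](C(C)C)(C(C)C)C(C)C)cc(O[Si](C(C)C)(C(C)C)C(C)C)cc1OCc1cc(CC=C(C)C)c(O[Si](C)(C)C(C)(C)C)c(CC=C(C)C)c1 | intermediate
11 | lithium enolate of 10 (lithium 1-arylethen-1-olate) | [Li]OC(=C)c1c(O[Si](C(C)C)(C(C)C)C(C)C)cc(O[Si](C(C)C)(C(C)C)C(C)C)cc1OCc1cc(CC=C(C)C)c(O[Si](C)(C)C(C)(C)C)c(CC=C(C)C)c1 | intermediate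
12 | 4,4,4-trifluoro-1-{2-[4-(tert-butyldimethylsilyloxy)-3,5-bis(3-methylbut-2-en-1-yl)benzyloxy]-4,6-bis(triisopropylsilyloxy)phenyl}butane-1,3-dione | O=C(CC(=O)C(F)(F)F)c1c(O[Si](C(C)C)(C(C)C)C(C)C)cc(O[Si](C(C)C)(C(C)C)C(C)C)cc1OCc1cc(CC=C(C)C)c(O[Si](C)(C)C(C)(C)C)c(CC=C(C)C)c1 | intermediate
13 | 2-diazo-1-{2-[4-(tert-butyldimethylsilyloxy)-3,5-bis(3-methylbut-2-en-1-yl)benzyloxy]-4,6-bis(triisopropylsilyloxy)phenyl}ethanone | [N-]=[N+]=CC(=O)c1c(O[Si](C(C)C)(C(C)C)C(C)C)cc(O[Si](C(C)C)(C(C)C)C(C)C)cc1OCc1cc(CC=C(C)C)c(O[Si](C)(C)C(C)(C)C)c(CC=C(C)C)c1 | intermediate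
14 | (2S)-2-[4-(tert-butyldimethylsilyloxy)-3,5-bis(3-methylbut-2-en-1-yl)phenyl]-5,7-bis(triisopropylsilyloxy)chroman-4-one | CC(C)=CCc1cc([C@H]2Oc3cc(O[Si](C(C)C)(C(C)C)C(C)C)cc(O[Si](C(C)C)(C(C)C)C(C)C)c3C(=O)C2)cc(CC=C(C)C)c1O[Si](C)(C)C(C)(C)C | intermediate
15 | lithium (2S)-2-[4-(tert-butyldimethylsilyloxy)-3,5-bis(3-methylbut-2-en-1-yl)phenyl]-5,7-bis(triisopropylsilyloxy)-2H-chromen-4-olate | CC(C)=CCc1cc([C@H]2Oc3cc(O[Si](C(C)C)(C(C)C)C(C)C)cc(O[Si](C(C)C)(C(C)C)C(C)C)c3C(O[Li])=C2)cc(CC=C(C)C)c1O[Si](C)(C)C(C)(C)C | intermediate
16 | (2R,3R)-2-[4-(tert-butyldimethylsilyloxy)-3,5-bis(3-methylbut-2-en-1-yl)phenyl]-3-hydroxy-5,7-bis(triisopropylsilyloxy)chroman-4-one | CC(C)=CCc1cc([C@H]2Oc3cc(O[Si](C(C)C)(C(C)C)C(C)C)cc(O[Si](C(C)C)(C(C)C)C(C)C)c3C(=O)[C@@H]2O)cc(CC=C(C)C)c1O[Si](C)(C)C(C)(C)C | intermediate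
17 | Cathayanon H, (2R,3R)-3,5,7-trihydroxy-2-[4-hydroxy-3,5-bis(3-methylbut-2-en-1-yl)phenyl]chroman-4-one | CC(C)=CCc1cc([C@H]2Oc3cc(O)cc(O)c3C(=O)[C@@H]2O)cc(CC=C(C)C)c1O | target

## Step count and least certain steps

Total: 9 steps. Longest linear sequence: 8 steps (1, 2, 3, 5, 6, 7, 8, 9 from compound 1). The branch from compound 8 runs through steps 4 to 9 (6 steps).

**Step 7 (key step).**
- Most likely failure: diversion of the carbenoid to the oxonium ylide at O1 followed by [1,2]-benzyl shift.
- Second failure: weak discrimination between the two benzylic hydrogens, because an unstabilised ketocarbenoid reacts through an early transition state.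
- Third failure: intermolecular cyclopropanation of a prenyl alkene if the stationary concentration of 13 is not kept low.
- Fallback: it sets out from 9 and 5 and returns at 14, replacing carbenoid chemistry by conjugate addition. Condensation of 9 with N,N-dimethylformamide dimethyl acetal should give the enaminone (E)-3-(dimethylamino)-1-[2-hydroxy-4,6-bis(triisopropylsilyloxy)phenyl]prop-2-en-1-one F1. In warm acetic acid F1 should close, with loss of dimethylamine, to 5,7-bis(triisopropylsilyloxy)-4H-chromen-4-one F2. Bromine–lithium exchange on 5 as in step 3 (through 6), quench with B(OiPr)3 and mild hydrolysis should give [4-(tert-butyldimethylsilyloxy)-3,5-bis(3-methylbut-2-en-1-yl)phenyl]boronic acid F3. Asymmetric 1,4-addition of F3 to F2 would then give 14. The catalyst would be [Rh(OH)(C8H12)]2 (monovalent rhodium; C8H12 is cycloocta-1,5-diene) with an electron-poor atropisomeric bisphosphine of the MeO-BIPHEP type, in the enantiomeric form that leads to (2S), in toluene–water near room temperature and without added base.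

**Step 8.**
- Most likely failure: E1cB opening of the enolate to the chalcone phenoxide, which erodes C2.
- Second failure: addition of the enolate to the sulfonyl imine formed from the oxidant.
- Third failure: incomplete trans selectivity.
- Fallback: it sets out from 14 and returns at 16, avoiding a metal enolate. Soft enolisation with Me3SiOTf and Et3N in CH2Cl2 at 0 °C should give the silyl enol ether (2S)-2-[4-(tert-butyldimethylsilyloxy)-3,5-bis(3-methylbut-2-en-1-yl)phenyl]-5,7-bis(triisopropylsilyloxy)-4-(trimethylsilyloxy)-2H-chromene F4. Rubottom oxidation with one equivalent of dimethyldioxirane in acetone at –78 °C should give the 3,4-epoxy-4-(trimethylsilyloxy)flavan F5 (C2 as in 14, epoxide oxygen anti to the C2 aryl group). Work-up with dilute citric acid opens F5 to 16. The fallback depends on the enol silane being much more nucleophilic than the prenyl alkenes, so the oxidant must be limiting and the temperature low.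

**Step 5.**
- Most likely failure: ionisation of the electron-rich benzylic oxyphosphonium, leading to C-benzylation of ring A or oligomerisation.
- Second failure: slow reaction of the chelated, hindered phenol.
- Fallback: it sets out from 7 and 9 and returns at 10. The Appel reaction of 7 (CBr4, PPh3, CH2Cl2, 0 °C) should give [4-(bromomethyl)-2,6-bis(3-methylbut-2-en-1-yl)phenoxy](tert-butyl)dimethylsilane F6. F6 is used crude to alkylate the phenoxide of 9 (K2CO3, acetone, rt) in a Williamson etherification.

**Step 1.**
- Most likely failure: competing O-alkylation, incomplete second alkylation, or over-alkylation to dienones, all of which depend on the aggregation state of the phenoxide.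
- Fallback: it sets out from 1 and returns at 5, replacing phenoxide alkylation by cross-coupling. Ortho di-iodination of 1 (N-iodosuccinimide, MeCN, catalytic CF3CO2H) should give 4-bromo-2,6-diiodophenol F7. Silylation (TBSCl, imidazole, DMF) gives tert-butyl(4-bromo-2,6-diiodophenoxy)dimethylsilane F8. A double Stille coupling with tributyl(3-methylbut-2-en-1-yl)stannane and Pd(PPh3)4 (zerovalent palladium) in DMF at moderate temperature should replace both C–I bonds in preference to C–Br and give 5.

## Further compounds

F1 | step 7 | (E)-3-(dimethylamino)-1-[2-hydroxy-4,6-bis(triisopropylsilyloxy)phenyl]prop-2-en-1-one | CN(C)/C=C/C(=O)c1c(O)cc(O[Si](C(C)C)(C(C)C)C(C)C)cc1O[Si](C(C)C)(C(C)C)C(C)C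
F2 | step 7 | 5,7-bis(triisopropylsilyloxy)-4H-chromen-4-one | O=c1ccoc2cc(O[Si](C(C)C)(C(C)C)C(C)C)cc(O[Si](C(C)C)(C(C)C)C(C)C)c12
F3 | step 7 | [4-(tert-butyldimethylsilyloxy)-3,5-bis(3-methylbut-2-en-1-yl)phenyl]boronic acid | CC(C)=CCc1cc(B(O)O)cc(CC=C(C)C)c1O[Si](C)(C)C(C)(C)C
F4 | step 8 | (2S)-2-[4-(tert-butyldimethylsilyloxy)-3,5-bis(3-methylbut-2-en-1-yl)phenyl]-5,7-bis(triisopropylsilyloxy)-4-(trimethylsilyloxy)-2H-chromene | CC(C)=CCc1cc([C@H]2Oc3cc(O[Si](C(C)C)(C(C)C)C(C)C)cc(O[Si](C(C)C)(C(C)C)C(C)C)c3C(O[Si](C)(C)C)=C2)cc(CC=C(C)C)c1O[Si](C)(C)C(C)(C)C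
F5 | step 8 | 3,4-epoxy-4-(trimethylsilyloxy)flavan derived from F4, epoxide oxygen anti to the C2 aryl group | CC(C)=CCc1cc([C@H]2Oc3cc(O[Si](C(C)C)(C(C)C)C(C)C)cc(O[Si](C(C)C)(C(C)C)C(C)C)c3[C@@]4(O[Si](C)(C)C)[C@@H]2O4)cc(CC=C(C)C)c1O[Si](C)(C)C(C)(C)C
F6 | step 5 | [4-(bromomethyl)-2,6-bis(3-methylbut-2-en-1-yl)phenoxy](tert-butyl)dimethylsilane | CC(C)=CCc1cc(CBr)cc(CC=C(C)C)c1O[Si](C)(C)C(C)(C)C
F7 | step 1 | 4-bromo-2,6-diiodophenol | Oc1c(I)cc(Br)cc1I
F8 | step 1 | tert-butyl(4-bromo-2,6-diiodophenoxy)dimethylsilane | CC(C)(C)[Si](C)(C)Oc1c(I)cc(Br)cc1I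
A1 | alternative 1 | (2R,3R)-7-hydroxy-3,5-bis(methoxymethoxy)-2-[4-(methoxymethoxy)-3,5-bis(3-methylbut-2-en-1-yl)phenyl]chroman-4-one | CC(C)=CCc1cc([C@H]2Oc3cc(O)cc(OCOC)c3C(=O)[C@@H]2OCOC)cc(CC=C(C)C)c1OCOC
A2 | alternative 1 | 2-{(2R,3R)-3-(ethynyloxy)-2-(methoxymethoxy)-3-[4-(methoxymethoxy)-3,5-bis(3-methylbut-2-en-1-yl)phenyl]propanoyl}-3-(methoxymethoxy)cyclobut-2-en-1-one | O=C1CC(OCOC)=C1C(=O)[C@H](OCOC)[C@H](OC#C)c1cc(CC=C(C)C)c(OCOC)c(CC=C(C)C)c1
A3 | alternative 2 | (2R,3R)-3,5,7-tris(methoxymethoxy)-2-[4-(methoxymethoxy)-3,5-bis(3-methylbut-2-en-1-yl)phenyl]chroman-4-one | CC(C)=CCc1cc([C@H]2Oc3cc(OCOC)cc(OCOC)c3C(=O)[C@@H]2OCOC)cc(CC=C(C)C)c1OCOC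
A4 | alternative 2 | 3,5-bis(methoxymethoxy)-2-(trimethylsilyl)phenyl trifluoromethanesulfonate | COCOc1cc(OCOC)c([Si](C)(C)C)c(OS(=O)(=O)C(F)(F)F)c1
A5 | alternative 2 | methyl (2R,3R)-3-hydroxy-2-(methoxymethoxy)-3-[4-(methoxymethoxy)-3,5-bis(3-methylbut-2-en-1-yl)phenyl]propanoate | COC(=O)[C@H](OCOC)[C@H](O)c1cc(CC=C(C)C)c(OCOC)c(CC=C(C)C)c1
A6 | alternative 2 | 1,2-didehydro-3,5-bis(methoxymethoxy)benzene (3,5-bis(methoxymethoxy)benzyne) | COCOC1=CC(OCOC)=CC#C1
A7 | alternative 3 | (2R,3R)-3-hydroxy-5,7-bis(methoxymethoxy)-2-[4-(methoxymethoxy)-3,5-bis(3-methylbut-2-en-1-yl)phenyl]chroman-4-one | CC(C)=CCc1cc([C@H]2Oc3cc(OCOC)cc(OCOC)c3C(=O)[C@@H]2O)cc(CC=C(C)C)c1OCOC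
A8 | alternative 3 | 2-{(1R)-1-[4-(methoxymethoxy)-3,5-bis(3-methylbut-2-en-1-yl)phenyl]-2-oxoethoxy}-4,6-bis(methoxymethoxy)benzaldehyde | O=C[C@H](Oc1cc(OCOC)cc(OCOC)c1C=O)c1cc(CC=C(C)C)c(OCOC)c(CC=C(C)C)c1
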